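**Retrosynthetic overview**
1. Last operation: the two catechol O-methyl groups are removed by carbonyl-anchored BCl3 cleavage. The naphthyl OMe and C4 are not touched.
2. Key disconnection C3–C4 (tetralone numbering): the β-carbon of the aryl ketone acts as a homoenolate, masked as a 1-arylcyclopropanol, and attacks the methine carbon of a naphtho-p-quinone methide. Both carbons are acceptors by nature. The step is intramolecular, runs under a chiral phosphoric acid, closes the cyclohexanone ring and sets the only stereocentre.
3. The cyclopropanol and the quinone methide precursor (a p-hydroxy diarylcarbinol) both come from one Kulinkovich reaction on a 3-arylphthalide. The lactone C=O becomes C1 and the lactone C3 becomes C4.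
4. The 3-arylphthalide comes from a Friedel–Crafts condensation of opianic acid with 5-methoxy-1-naphthol.
5. Ring order: both arenes are bought. The lactone (temporary) is formed first, then the cyclopropane (temporary), then the cyclohexanone ring of the tetralone.

Assumption: opianic acid 1 and 5-methoxy-1-naphthol 2 are taken as catalogue chemicals, and the acid enantiomer that gives the (S)-product in step 3 is chosen by trial (both mirror images are sold, and the first run shows the sense of induction).

**Step 1**
Reactants: 1 opianic acid (6-formyl-2,3-dimethoxybenzoic acid); 2 5-methoxynaphthalen-1-ol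
Product: 3 (±)-3-(4-hydroxy-8-methoxynaphthalen-1-yl)-6,7-dimethoxy-2-benzofuran-1(3H)-one
Conditions: CF3CO2H/CH2Cl2 (1:4), 1.1 equiv of 1, 0 °C to rt, 4 h
Reagents that add atoms: none
Why: Friedel–Crafts hydroxyalkylation/lactonisation, in which 1 reacts through its 3-hydroxyphthalide tautomer as an acyloxy-benzylic cation that attacks 2 at C4, the α-position para to the free OH (the stronger donor, and the same peri-alkoxy α-site at which 1,5-dialkoxynaphthalenes are formylated, brominated and acylated); the new stereocentre is racemic and is erased in step 3.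

**Step 2**
Reactants: 3 (±)-3-(4-hydroxy-8-methoxynaphthalen-1-yl)-6,7-dimethoxy-2-benzofuran-1(3H)-one
Product: 6 (±)-1-{6-[hydroxy(4-hydroxy-8-methoxynaphthalen-1-yl)methyl]-2,3-dimethoxyphenyl}cyclopropan-1-ol, via acetal-protected phthalide 4 (not isolated), via acetal-protected cyclopropanol 5 (not isolated)
Conditions: ethyl vinyl ether (5 equiv), pyridinium p-toluenesulfonate (5 mol %), CH2Cl2, rt, evaporate; Ti(OiPr)4 (1.2 equiv), EtMgBr (3.2 equiv, slow addition), THF, 0 °C to rt; 10 % aq citric acid/THF, rt, 1 h
Reagents that add atoms: EtMgBr, CC[Mg]Br (gives the CH2CH2 unit of 5 and 6); ethyl vinyl ether, C=COCC (stays only in intermediates 4 and 5)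
Why: Kulinkovich reaction, in which the titanacyclopropane from Ti(OiPr)4 and EtMgBr acts as a 1,2-dicarbanion on the lactone carbonyl and gives the cyclopropanol while the lactone oxygen is released as the benzylic carbinol, so both partners of step 3 appear in one operation; the naphthol is masked as its base-stable 1-ethoxyethyl acetal because a magnesium naphtholate would expel the lactone carboxylate to a quinone methide that EtMgBr would trap, the acetal falls off in the citric acid work-up, and no stereocentre of the target is set (6 is racemic).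

**Step 3**
Reactants: 6 (±)-1-{6-[hydroxy(4-hydroxy-8-methoxynaphthalen-1-yl)methyl]-2,3-dimethoxyphenyl}cyclopropan-1-ol
Product: 9 (S)-4-(4-hydroxy-8-methoxynaphthalen-1-yl)-7,8-dimethoxy-3,4-dihydronaphthalen-1(2H)-one, via spiro-phthalan 7 (not isolated), via quinone methide 8 (not isolated)
Conditions: 3,3'-bis(2,4,6-triisopropylphenyl)-1,1'-binaphthyl-2,2'-diyl hydrogen phosphate (10 mol %; enantiomer chosen for the (S)-ketone 9), 4 Å MS, ClCH2CH2Cl (0.01 M), 40 °C
Reagents that add atoms: none
Why: Proposed new method: the chiral phosphoric acid dehydrates the p-hydroxy diarylcarbinol to the planar (E)-naphthoquinone methide 8 (the O-closed spiro-phthalan 7 forms faster but re-ionises under the same acid, so it is only a reservoir), and inside the hydrogen-bonded complex (P–OH to the quinone methide carbonyl, P=O to the cyclopropanol O–H) the strained, oxygen-activated C1–CH2 bond of the cyclopropanol acts as a ketone homoenolate and delivers its CH2 carbon, which lies about 2.5 Å from the electrophilic methine in the reactive rotamer, to one face of 8 in an irreversible 1,6-addition that releases ring strain, rearomatises the naphthol, closes the tetralone ring and sets C4 as (S) stereoconvergently from racemic 6; the closest known reaction types are the Lewis-acid-promoted ring-opening 1,6-addition of cyclopropanols to p-quinone methides, chiral-phosphoric-acid-catalysed 1,6-additions to p-quinone methides generated in situ from p-hydroxybenzyl alcohols, and intramolecular cyclopropanol/oxocarbenium cyclisations.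

**Step 4**
Reactants: 9 (S)-4-(4-hydroxy-8-methoxynaphthalen-1-yl)-7,8-dimethoxy-3,4-dihydronaphthalen-1(2H)-one
Product: 10 (S)-7,8-dihydroxy-4-(4-hydroxy-8-methoxynaphthalen-1-yl)-3,4-dihydronaphthalen-1(2H)-one (target)
Conditions: BCl3 (1 M in CH2Cl2, 4 equiv), CH2Cl2, −78 °C to rt, 12 h; aq NaHCO3
Reagents that add atoms: none
Why: Chelation-relay ether cleavage, in which BCl3 binds the C1 carbonyl and cleaves the adjacent 8-OMe, the resulting aryloxydichloroborane binds and cleaves the neighbouring 7-OMe to a cyclic catechol borate (the way 2,3,4-trimethoxyaryl carbonyl compounds give 2,3-dihydroxy-4-methoxy products), and the isolated naphthyl OMe has no anchoring group and is not cleaved by BCl3 at or below rt; C4 is not an enolisable position and keeps its (S) configuration.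

**Compound list**
1 | opianic acid (6-formyl-2,3-dimethoxybenzoic acid) | O=Cc1ccc(OC)c(OC)c1C(=O)O | starting material
2 | 5-methoxynaphthalen-1-ol | COc1cccc2c(O)cccc12 | starting material
3 | (±)-3-(4-hydroxy-8-methoxynaphthalen-1-yl)-6,7-dimethoxy-2-benzofuran-1(3H)-one | COc1ccc2c(c1OC)C(=O)OC2c1ccc(O)c2cccc(OC)c12 | intermediate
4 | 3-[4-(1-ethoxyethoxy)-8-methoxynaphthalen-1-yl]-6,7-dimethoxy-2-benzofuran-1(3H)-one (diastereomer mixture, not isolated) | COc1ccc2c(c1OC)C(=O)OC2c1ccc(OC(C)OCC)c2cccc(OC)c12 | intermediate
5 | 1-{6-[[4-(1-ethoxyethoxy)-8-methoxynaphthalen-1-yl](hydroxy)methyl]-2,3-dimethoxyphenyl}cyclopropan-1-ol (diastereomer mixture, not isolated) | CCOC(C)Oc1ccc(C(O)c2ccc(OC)c(OC)c2C2(O)CC2)c2c(OC)cccc12 | intermediate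
6 | (±)-1-{6-[hydroxy(4-hydroxy-8-methoxynaphthalen-1-yl)methyl]-2,3-dimethoxyphenyl}cyclopropan-1-ol | COc1cccc2c(O)ccc(C(O)c3ccc(OC)c(OC)c3C3(O)CC3)c12 | intermediate
7 | (±)-3'-(4-hydroxy-8-methoxynaphthalen-1-yl)-6',7'-dimethoxy-3'H-spiro[cyclopropane-1,1'-[2]benzofuran] (not isolated) | COc1cccc2c(O)ccc(C3OC4(CC4)c4c3ccc(OC)c4OC)c12 | intermediate
8 | (E)-4-{[2-(1-hydroxycyclopropyl)-3,4-dimethoxyphenyl]methylidene}-5-methoxynaphthalen-1(4H)-one (aryl group turned away from the peri OMe, not isolated) | O=C1C=C/C(=C\c2ccc(OC)c(OC)c2C2(O)CC2)c2c(OC)cccc12 | intermediate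
9 | (S)-4-(4-hydroxy-8-methoxynaphthalen-1-yl)-7,8-dimethoxy-3,4-dihydronaphthalen-1(2H)-one | COc1cccc2c(O)ccc([C@@H]3CCC(=O)c4c3ccc(OC)c4OC)c12 | intermediate
10 | (S)-7,8-dihydroxy-4-(4-hydroxy-8-methoxynaphthalen-1-yl)-3,4-dihydronaphthalen-1(2H)-one | COc1cccc2c(O)ccc([C@@H]3CCC(=O)c4c3ccc(O)c4O)c12 | target

**Totals**
Total step count: 4. Longest linear sequence: 4 (1 or 2 → 3 → 6 → 9 → 10).

**Three steps most likely to fail**

*Most at risk: step 3.*
- The σ-bond of a neutral cyclopropanol is a weak nucleophile.
- The O-closed 7 may be too deep a resting state.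
- The ee of a new reaction cannot be predicted.

The fallback makes the same C3–C4 bond intermolecularly with a preformed metal homoenolate and closes the ring afterwards. It sets out from 3 and comes back at 9.
- 3 is treated in THF at −20 °C with commercial 3-ethoxy-3-oxopropylzinc bromide (3 equiv), Cu(OTf)2 (5 mol %) and the BINOL phosphoramidite of bis(1-phenylethyl)amine (10 mol %; the diastereomer with unlike axial and amine configurations, as the enantiomer that delivers (S)-F2).
- The first equivalent of the zinc reagent deprotonates the naphthol. The zinc naphtholate then pushes out the lactone carboxylate and gives, as its zinc salt, 6-[(E)-(8-methoxy-4-oxonaphthalen-1(4H)-ylidene)methyl]-2,3-dimethoxybenzoic acid F1.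
- The copper homoenolate adds 1,6 to F1 and gives (S)-6-[4-ethoxy-1-(4-hydroxy-8-methoxynaphthalen-1-yl)-4-oxobutyl]-2,3-dimethoxybenzoic acid F2.
- MeI/KHCO3 in DMF alkylates only the carboxylate and gives the methyl ester F3.
- LiHMDS (3 equiv, THF, −78 to 0 °C) closes the ring by Dieckmann condensation to ethyl (4S)-4-(4-hydroxy-8-methoxynaphthalen-1-yl)-7,8-dimethoxy-1-oxo-1,2,3,4-tetrahydronaphthalene-2-carboxylate F4.
- LiCl in wet DMSO at 140 °C (Krapcho) removes the ester and delivers 9.

*Second: step 1.* Attack at C2 (ortho to OH) or at C8 (para to OMe) of 2 may compete with the hindered C4. The fallback fixes the site with a halogen and makes the bond by carbonyl addition instead of electrophilic substitution. It sets out from 2 (and 1) and comes back at 4.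
- NBS in MeCN at −20 °C gives 4-bromo-5-methoxynaphthalen-1-ol F5. Isomers are removed at this cheap stage, and the structure is proven by NOE.
- Ethyl vinyl ether with pyridinium p-toluenesulfonate gives 1-bromo-4-(1-ethoxyethoxy)-8-methoxynaphthalene F6.
- n-BuLi in THF at −78 °C gives [4-(1-ethoxyethoxy)-8-methoxynaphthalen-1-yl]lithium F7.
- F7 adds to the aldehyde of methyl 6-formyl-2,3-dimethoxybenzoate F8, made from 1 with MeI/KHCO3 in DMF.
- The lithium alkoxide closes onto the neighbouring ester and gives 4 directly.

*Third: step 2.* The lactone carbonyl is electron-rich and flanked by an OMe group, so plain Grignard addition may outrun the titanium cycle. The fallback builds the three-membered ring by methylenation and cyclopropanation. It sets out from 4 (isolated for this purpose) and comes back at 7.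
- Cp2TiMe2 in toluene at 70 °C turns the lactone into the enol ether 1-[4-(1-ethoxyethoxy)-8-methoxynaphthalen-1-yl]-4,5-dimethoxy-3-methylidene-1,3-dihydro-2-benzofuran F9.
- Et2Zn/CH2I2 in CH2Cl2 at 0 °C cyclopropanates the enol ether to the acetal-protected spiro-phthalan F10.
- Citric acid in aq THF removes the acetal to give 7, which is isolated this time.
- 7 enters step 3 as the resting state of that reaction.

**Further compounds**
F1 | step 3 | 6-[(E)-(8-methoxy-4-oxonaphthalen-1(4H)-ylidene)methyl]-2,3-dimethoxybenzoic acid (formed as zinc carboxylate) | O=C1C=C/C(=C\c2ccc(OC)c(OC)c2C(=O)O)c2c(OC)cccc12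
F2 | step 3 | (S)-6-[4-ethoxy-1-(4-hydroxy-8-methoxynaphthalen-1-yl)-4-oxobutyl]-2,3-dimethoxybenzoic acid | COc1cccc2c(O)ccc([C@@H](c3ccc(OC)c(OC)c3C(=O)O)CCC(=O)OCC)c12
F3 | step 3 | methyl (S)-6-[4-ethoxy-1-(4-hydroxy-8-methoxynaphthalen-1-yl)-4-oxobutyl]-2,3-dimethoxybenzoate | COc1cccc2c(O)ccc([C@@H](c3ccc(OC)c(OC)c3C(=O)OC)CCC(=O)OCC)c12
F4 | step 3 | ethyl (4S)-4-(4-hydroxy-8-methoxynaphthalen-1-yl)-7,8-dimethoxy-1-oxo-1,2,3,4-tetrahydronaphthalene-2-carboxylate (C2 epimers/enol) | COc1cccc2c(O)ccc([C@@H]3CC(C(=O)OCC)C(=O)c4c3ccc(OC)c4OC)c12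
F5 | step 1 | 4-bromo-5-methoxynaphthalen-1-ol | COc1cccc2c(O)ccc(Br)c12
F6 | step 1 | 1-bromo-4-(1-ethoxyethoxy)-8-methoxynaphthalene | CCOC(C)Oc1ccc(Br)c2c(OC)cccc12
F7 | step 1 | [4-(1-ethoxyethoxy)-8-methoxynaphthalen-1-yl]lithium | CCOC(C)Oc1ccc([Li])c2c(OC)cccc12
F8 | step 1 | methyl 6-formyl-2,3-dimethoxybenzoate | COC(=O)c1c(C=O)ccc(OC)c1OC
F9 | step 2 | 1-[4-(1-ethoxyethoxy)-8-methoxynaphthalen-1-yl]-4,5-dimethoxy-3-methylidene-1,3-dihydro-2-benzofuran | C=C1OC(c2ccc(OC(C)OCC)c3cccc(OC)c23)c2ccc(OC)c(OC)c12
F10 | step 2 | 3'-[4-(1-ethoxyethoxy)-8-methoxynaphthalen-1-yl]-6',7'-dimethoxy-3'H-spiro[cyclopropane-1,1'-[2]benzofuran] | CCOC(C)Oc1ccc(C2OC3(CC3)c3c2ccc(OC)c3OC)c2c(OC)cccc12
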